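The earlier runs and the new flask are simulated on assumed constants, noise included.

- G is the product I follow. In the oak run, at 14 min, it already stands at 32.4 % of the Z charged, and by 83 min it reads 38.6 %.

all flasks: L 5.00 × 10⁻⁴ M
- oak: Z 0.0500 M; Q 0.0550 M
- cedar: Z 0.0300 M; Q 0.0350 M
- larch: Z 0.0500 M; Q 0.0830 M
- ash: Z 0.0250 M; Q 0.0550 M
- birch: Z 0.0110 M; Q 0.0550 M; time 83 min

- oak run (time / min: [G] / M): 14: 0.0162; 28: 0.0180; 42: 0.0188; 55: 0.0189; 69: 0.0191; 83: 0.0193
- cedar run (time / min: [G] / M): 14: 0.0113; 28: 0.0131; 42: 0.0128; 55: 0.0139; 69: 0.0139; 83: 0.0140
- larch run (time / min: [G] / M): 14: 0.0173; 28: 0.0194; 42: 0.0194; 55: 0.0194; 69: 0.0206; 83: 0.0198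
- ash run (time / min: [G] / M): 14: 0.0104; 28: 0.0112; 42: 0.0117; 55: 0.0114; 69: 0.0136; 83: 0.0130

(standard deviation of a reading: 5 × 10⁻⁴ M)

- Overall: Z + Q -> G, with L as catalyst.
- Constant volume, constant temperature.
- A reading of a species includes what of it is bound.
- An order is taken over about fifteen percent of the charge, up and down.

- the power of [Q] that the first rate follows, about the charge of the oak run; measure it at two percent of Z made into G
- the power of [Z] that the first rate follows, about the charge of the oak run; measure it at two percent of Z made into G (one fixed amount of G, the same in the runs compared)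
- G in the birch run at 83 min, as a share of the Z charged

- First rung, the climb: it lies before the first oak reading, so no reading shows the first rate.
- Second rung, the bend: from 14 min to 42 min, oak gains 5.20 % of its Z.
- Third rung, the stall: from 42 min to 83 min, oak gains 1.00 %, which is less than on the second rung. At that point G accounts for 35.1 % of the Q charged, so the oak stall comes with Q still present.
- Larch has 1.51 times the Q of oak, yet the ratio of the last readings of larch and oak gives a power of Q near 0.0622, a figure that carries the scatter.
- I call dose the logarithm of one over the share of Z not turned into G, which for oak at 83 min reads 0.488. A single pseudo-first-order route with the same L history gives one dose at any Z charge.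
- Ash reads 0.734, more than oak, so I take a second loss of Z that grows with the charge, and I keep the power of Z in the first rate near 1.
- A straight line through oak and ash gives birch a dose of 0.872, so my birch share is 58.2 %.
- The forecast gives 0.1 for Q, 0.42 for Z and 65 % for birch, reasoning that “The plateau fraction rises as Z falls”. It parts from my reckoning on the power of Z and on the birch share.
- The flask gives 0.091 for Q, 1.0 for Z and 60.0 % for birch.

    L + Z ⇌ LZ (293.4 M⁻¹ min⁻¹, 31.38 min⁻¹)
    LZ + Q → G + L (9120 M⁻¹ min⁻¹)
    2 Z → Qa (2.364 M⁻¹ min⁻¹)
    2 L → 2 Jy (291.0 M⁻¹ min⁻¹)

- Measured against the first rate of oak, the first rate in ash is 0.47, with half the Z. Birch ends at a dose of 0.917, against 0.872 reckoned and 0.488 read for oak. Birch stops short because of the conversion of 2 Z into Qa and the conversion of 2 L into 2 Jy. Without the conversion of 2 Z into Qa the birch dose is 1.52, and without the conversion of 2 L into 2 Jy the birch dose is 1.88.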